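Ring A is assembled last, onto a completed ring B. Only the enolised carbonyl carbon C5 is missing between C4a of the pyranone and C6, and carbon monoxide supplies it: palladium enters a C4a–I bond, takes up CO and acylates C6 of a pendant β-keto ester, so that C4a–C5 and C5–C6 form and ring A closes in one operation. Because C8 is quaternary and already bonded to C7 and C8a, the two reacting ends are held close and no stereocentre is created or endangered. The precursor is the C4a-iodinated cis-2,3-dimethyl-2,3-dihydropyran-4-one whose C8a bears that quaternary carbon with prenyl, the limonene-derived branched chain and the β-keto ester arm.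

Key step: step 19

Remark on numbering: C2 to C8a are the atoms of the chromene core of the target, and the same labels are used for these atoms in all intermediates.
Remark on the ester: the β-keto ester arm is carried as its 2-(trimethylsilyl)ethyl ester and not as a tert-butyl ester, so that it is later removed with fluoride; protic acid able to cleave a tert-butyl ester would add to the two 1,1-disubstituted alkenes and could cyclise the prenyl group onto the enolised trione.
Remark on the chain: C4 of (R)-limonene already has the configuration required at the chain stereocentre, so this centre is taken from the chiral pool and needs no stereoselective step.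
Assumption for step 7: the N-spiro ammonium salt (S,S)-3,4,5-trifluorophenyl-NAS bromide (nitrogen spiro-linked to two 1,1'-binaphthalene-2,2'-diyldimethylene units, one of them carrying 3,4,5-trifluorophenyl groups at its 3- and 3'-positions) is taken to deliver the allylic bromide to the enolate face that gives (R)-13, by analogy with its sense for α-alkyl tert-butyl malonates; if correlation shows the opposite, the (R,R)-salt is used.
Assumption for step 21: the (5aR,10bS)-triazolium salt is taken to leave the Si face of the β-carbon of the acyl azolium open; if correlation shows the opposite, its (5aS,10bR) antipode is used.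

Step 1
Reactants: 1 (+)-limonene 1,2-oxide (4R; cis/trans mixture at the epoxide)
Product: 3 (3R)-6-oxo-3-(prop-1-en-2-yl)heptanal, via limonene-1,2-diol 2 (not isolated)
Conditions: H5IO6, THF/H2O, 0 °C to rt
Reagents that add atoms: water, O
Why: Acid-mediated opening of the epoxide to the 1,2-diol and glycol cleavage by periodate (Malaprade reaction) should occur in one pot, leaving the isopropenyl group and the terpene stereocentre, which becomes the chain stereocentre, untouched.

Step 2
Reactants: 3 (3R)-6-oxo-3-(prop-1-en-2-yl)heptanal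
Product: 4 (3R)-6-oxo-3-(prop-1-en-2-yl)heptanoic acid
Conditions: NaClO2, NaH2PO4, 2-methylbut-2-ene, t-BuOH/H2O, 0 °C to rt
Reagents that add atoms: sodium chlorite, [Na+].[O-]Cl=O
Why: Chlorite oxidation of the aldehyde (Pinnick oxidation) is selective for CHO over the ketone, and the alkene scavenger removes hypochlorous acid before it can add to the isopropenyl group.

Step 3
Reactants: 4 (3R)-6-oxo-3-(prop-1-en-2-yl)heptanoic acid
Product: 5 (3R)-6-methyl-3-(prop-1-en-2-yl)hept-6-enoic acid
Conditions: Ph3PCH3Br, KOtBu (excess), THF, 0 °C to rt; then dilute HCl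
Reagents that add atoms: methyltriphenylphosphonium bromide, C[P+](c1ccccc1)(c1ccccc1)c1ccccc1.[Br-]
Why: Wittig methylenation of the methyl ketone proceeds on the carboxylate salt, which is inert to the ylide, and the stereocentre is alpha to neither carbonyl and cannot epimerise.

Step 4
Reactants: 5 (3R)-6-methyl-3-(prop-1-en-2-yl)hept-6-enoic acid
Product: 7 (3S)-3-(iodomethyl)-2,6-dimethylhepta-1,6-diene, via Barton ester 6 (not isolated)
Conditions: 1-hydroxypyridine-2(1H)-thione, N,N'-dicyclohexylcarbodiimide (DCC), 4-(dimethylamino)pyridine (cat.), CH2Cl2, rt, dark; then CHI3, visible light, rt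
Reagents that add atoms: 1-hydroxypyridine-2(1H)-thione, ON1C=CC=CC1=S; iodoform, IC(I)I
Why: Radical decarboxylative iodination (Barton decarboxylation): the thiohydroxamate ester fragments under light and the primary radical should abstract iodine from iodoform faster than it cyclises onto either alkene or undergoes vinyl migration, so the neighbouring stereocentre is kept (its descriptor becomes S only because iodine outranks carbon).

Step 5
Reactants: 8 3-(tert-butoxy)-3-oxopropanoic acid; 9 2,2-diphenylethanol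
Product: 10 tert-butyl 2,2-diphenylethyl malonate
Conditions: 1-ethyl-3-[3-(dimethylamino)propyl]carbodiimide hydrochloride (EDC·HCl), 4-(dimethylamino)pyridine (cat.), CH2Cl2, 0 °C to rt
Reagents that add atoms: none
Why: Carbodiimide esterification (Steglich esterification) of the malonic half-ester with a primary alcohol gives the mixed diester whose two carboxyl groups can later be told apart by a chiral cation and by a hydride reagent.

Step 6
Reactants: 10 tert-butyl 2,2-diphenylethyl malonate; 7 (3S)-3-(iodomethyl)-2,6-dimethylhepta-1,6-diene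
Product: 11 mixed malonate carrying the branched chain at C2 (both C2 epimers)
Conditions: NaH, DMF, 0 °C; then 7, 60 °C (10 in excess)
Reagents that add atoms: none
Why: SN2 alkylation of the sodium malonate by the primary iodide, in which the soft and weakly basic nucleophile should substitute and not eliminate at the β-branched carbon and the excess of 10 suppresses dialkylation; the new malonate CH is a labile centre that is overwritten in step 7.

Step 7
Reactants: 11 mixed malonate carrying the branched chain; 12 prenyl bromide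
Product: 13 (2R)-2-prenyl-2-(branched chain) tert-butyl 2,2-diphenylethyl malonate
Conditions: (S,S)-3,4,5-trifluorophenyl-NAS bromide (5 mol%), 50% aq. KOH, toluene, −40 °C
Reagents that add atoms: none
Why: Enantioselective phase-transfer alkylation of an α-monosubstituted mixed malonate with an allylic bromide, in which the chiral ammonium cation pairs with the enolate, distinguishes the tert-butyl from the diphenylethyl ester and should deliver prenyl to the face that makes quaternary C8 (R); since the chain centre is already fixed, any minor C8 epimer is a diastereomer and can be removed by chromatography.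

Step 8
Reactants: 13 (2R)-2-prenyl-2-(branched chain) tert-butyl 2,2-diphenylethyl malonate
Product: 14 tert-butyl (2R)-2-formyl-5-methyl-2-[(2R)-5-methyl-2-(prop-1-en-2-yl)hex-5-en-1-yl]hex-4-enoate
Conditions: iBu2AlH, CH2Cl2, −78 °C; aq. potassium sodium tartrate
Reagents that add atoms: none
Why: Partial reduction of an ester to the aldehyde, in which the primary diphenylethyl ester gives a tetrahedral aluminate held by chelation to the neighbouring ester at −78 °C while the bulky tert-butyl ester is not attacked, and the aldehyde has no α-hydrogen so C8 cannot epimerise.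

Step 9
Reactants: 15 (S)-4-benzyl-3-propionyloxazolidin-2-one; 16 acetaldehyde
Product: 17 (4S)-4-benzyl-3-[(2S,3R)-3-hydroxy-2-methylbutanoyl]oxazolidin-2-one
Conditions: Bu2BOTf, iPr2NEt, CH2Cl2, −78 to 0 °C; then pH 7 buffer, MeOH, H2O2
Reagents that add atoms: none
Why: Boron-mediated Evans syn-aldol reaction, in which the Z-enolate reacts through a closed chair transition state on the face away from the benzyl group and so sets the 2S centre (later C3) and the 3R centre (later C2) that become the cis-2,3-dimethyl unit of ring B.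

Step 10
Reactants: 17 (4S)-4-benzyl-3-[(2S,3R)-3-hydroxy-2-methylbutanoyl]oxazolidin-2-one
Product: 18 (2S,3R)-3-hydroxy-N-methoxy-N,2-dimethylbutanamide
Conditions: MeONHMe·HCl, AlMe3, CH2Cl2, −10 to 0 °C
Reagents that add atoms: N,O-dimethylhydroxylamine hydrochloride, CNOC.Cl
Why: Aluminium amide aminolysis of the imide, in which the free β-hydroxyl directs the aluminium amide to the exocyclic carbonyl and the auxiliary is released without touching either stereocentre.

Step 11
Reactants: 18 (2S,3R)-3-hydroxy-N-methoxy-N,2-dimethylbutanamide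
Product: 19 (2S,3R)-3-[(tert-butyldimethylsilyl)oxy]-N-methoxy-N,2-dimethylbutanamide
Conditions: TBSCl, imidazole, DMF, rt
Reagents that add atoms: tert-butyldimethylsilyl chloride, CC(C)(C)[Si](C)(C)Cl
Why: Silylation of the secondary alcohol protects the future O1 during the enolate chemistry and blocks retro-aldol cleavage.

Step 12
Reactants: 19 (2S,3R)-3-[(tert-butyldimethylsilyl)oxy]-N-methoxy-N,2-dimethylbutanamide
Product: 20 (3S,4R)-4-[(tert-butyldimethylsilyl)oxy]-3-methylpentan-2-one
Conditions: MeMgBr, THF, −20 to 0 °C; aq. NH4Cl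
Reagents that add atoms: methylmagnesium bromide, C[Mg]Br
Why: Addition of the Grignard reagent to the N-methoxy-N-methylamide stops at the chelated tetrahedral intermediate (Weinreb ketone synthesis) and gives the methyl ketone without epimerising the α-centre.

Step 13
Reactants: 20 (3S,4R)-4-[(tert-butyldimethylsilyl)oxy]-3-methylpentan-2-one; 14 tert-butyl (2R)-2-formyl-5-methyl-2-[(2R)-5-methyl-2-(prop-1-en-2-yl)hex-5-en-1-yl]hex-4-enoate
Product: 21 β-hydroxy ketone joining C8a to the aldol unit (both carbinol epimers)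
Conditions: LiN(iPr)2, THF, −78 °C; then 14, −78 °C; aq. NH4Cl at −78 °C
Reagents that add atoms: none
Why: Kinetic deprotonation occurs at the methyl group and the lithium enolate adds to the non-enolisable neopentyl aldehyde (aldol addition); the new carbinol centre is not controlled and is removed in step 14.

Step 14
Reactants: 21 β-hydroxy ketone
Product: 22 silyl-protected β-diketone
Conditions: 1,1,1-triacetoxy-1,1-dihydro-1,2-benziodoxol-3(1H)-one, NaHCO3, CH2Cl2, 0 °C to rt
Reagents that add atoms: none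
Why: Dess–Martin oxidation converts the β-hydroxy ketone into the β-diketone under buffered, non-epimerising conditions that leave the alkenes, the silyl ether and the tert-butyl ester intact.

Step 15
Reactants: 22 silyl-protected β-diketone
Product: 25 tert-butyl (2R)-2-[(2R,3S)-2,3-dimethyl-4-oxo-3,4-dihydro-2H-pyran-6-yl]-5-methyl-2-[(2R)-5-methyl-2-(prop-1-en-2-yl)hex-5-en-1-yl]hex-4-enoate, via hydroxy diketone 23 (not isolated), via cyclic hemiketal 24 (not isolated)
Conditions: HF (48% aq.), MeCN, 0 °C to rt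
Reagents that add atoms: none
Why: Desilylation frees the δ-hydroxyl, which adds to the C8a carbonyl to give the six-membered hemiketal and then loses water (cyclodehydration to the vinylogous ester); the acid is too weak to protonate the 1,1-disubstituted alkenes or to enolise C3, so the cis-2,3-dimethyl relationship should be kept.

Step 16
Reactants: 25 pyranone tert-butyl ester
Product: 26 tert-butyl (2R)-2-[(2R,3S)-5-iodo-2,3-dimethyl-4-oxo-3,4-dihydro-2H-pyran-6-yl]-5-methyl-2-[(2R)-5-methyl-2-(prop-1-en-2-yl)hex-5-en-1-yl]hex-4-enoate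
Conditions: N-iodosuccinimide, MeCN, 0 °C to rt, dark
Reagents that add atoms: N-iodosuccinimide, O=C1CCC(=O)N1I
Why: Electrophilic iodination of the push–pull alkene, in which C4a as the α-carbon of the vinylogous ester is the most nucleophilic carbon and simply loses its proton after attack, whereas iodonium transfer to the isolated alkenes is reversible when no nucleophile is present.

Step 17
Reactants: 26 iodopyranone tert-butyl ester
Product: 28 (2R)-2-[(2R,3S)-5-iodo-2,3-dimethyl-4-oxo-3,4-dihydro-2H-pyran-6-yl]-5-methyl-2-[(2R)-5-methyl-2-(prop-1-en-2-yl)hex-5-en-1-yl]hex-4-enoic acid, via trimethylsilyl ester 27 (not isolated)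
Conditions: TMSOTf, 2,6-lutidine, CH2Cl2, 0 °C; then pH 4 citrate buffer
Reagents that add atoms: trimethylsilyl trifluoromethanesulfonate, C[Si](C)(C)OS(=O)(=O)C(F)(F)F
Why: Silyl triflate cleavage of the tert-butyl ester (loss of 2-methylpropene from the O-silylated ester) avoids protic acid, so the isopropenyl and prenyl groups should survive, and the silyl ester is hydrolysed on work-up.

Step 18
Reactants: 28 iodopyranone acid; 29 Meldrum's acid; 30 2-(trimethylsilyl)ethanol
Product: 34 2-(trimethylsilyl)ethyl (4R)-4-[(2R,3S)-5-iodo-2,3-dimethyl-4-oxo-3,4-dihydro-2H-pyran-6-yl]-7-methyl-4-[(2R)-5-methyl-2-(prop-1-en-2-yl)hex-5-en-1-yl]-3-oxooct-6-enoate, via acid chloride 31 (not isolated), via acyl Meldrum's acid 32 (not isolated), via acylketene 33 (not isolated)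
Conditions: 1-chloro-N,N,2-trimethylprop-1-en-1-amine, CH2Cl2, 0 °C; then 29, pyridine, 0 °C to rt; then 30, toluene, 80 °C
Reagents that add atoms: 1-chloro-N,N,2-trimethylprop-1-en-1-amine, CC(C)=C(Cl)N(C)C
Why: Acylation of Meldrum's acid by the acid chloride and thermal loss of acetone and carbon dioxide give an acylketene that the alcohol traps as the β-keto ester; every stage is neutral or weakly basic, so C3 and the alkenyl iodide are not affected.

Step 19
Reactants: 34 iodo β-keto ester precursor; 35 carbon monoxide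
Product: 36 2-(trimethylsilyl)ethyl (2R,3S,8R)-5-hydroxy-2,3-dimethyl-8-(3-methylbut-2-en-1-yl)-8-[(2R)-5-methyl-2-(prop-1-en-2-yl)hex-5-en-1-yl]-4,7-dioxo-3,4,7,8-tetrahydro-2H-chromene-6-carboxylate
Conditions: Pd(OAc)2 (10 mol%), 4,5-bis(diphenylphosphino)-9,9-dimethylxanthene (Xantphos, 12 mol%), MgCl2, Et3N, CO (5 bar), MeCN, 60 °C; citric acid work-up
Reagents that add atoms: none
Why: Zerovalent palladium, formed from Pd(OAc)2 and the diphosphine under CO, adds oxidatively to the C4a–I bond of the α-iodo vinylogous ester, CO inserts to give the acylpalladium iodide at the future C5, and the magnesium-chelated enolate of the β-keto ester attacks this acyl group through C6, which releases zerovalent palladium while Et3N takes up HI. The closest known reaction type is the palladium-catalysed carbonylative α-acylation of 1,3-dicarbonyl compounds with aryl or alkenyl halides under MgCl2 and Et3N, run here intramolecularly. Ring A closes as a six-membered carbocycle by 6-exo-trig attack of C6 on the acyl carbon C5, helped by the geminal substitution at C8 that holds both reacting arms together. No stereocentre is formed: C8, C2, C3 and the chain centre are fixed beforehand, and the weak amine base with the magnesium salt should not enolise C3. The step needs CO insertion to outrun carbopalladation of the prenyl or isopropenyl alkenes and direct enolate coupling, which CO pressure and the wide-bite-angle ligand secure, and it needs C- over O-acylation, which the magnesium chelate favours. Any enol ester formed through the C7 oxygen should rearrange under the same conditions to the chelated tricarbonyl compound, the thermodynamic product.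

Step 20
Reactants: 36 bicyclic 2-(trimethylsilyl)ethyl ester
Product: 38 (2R,3S,8R)-5-hydroxy-2,3-dimethyl-8-(3-methylbut-2-en-1-yl)-8-[(2R)-5-methyl-2-(prop-1-en-2-yl)hex-5-en-1-yl]-2,3-dihydro-4H-chromene-4,7(8H)-dione, via carboxylic acid 37 (not isolated)
Conditions: Bu4NF, THF, 0 °C to rt; then AcOH, 40 °C
Reagents that add atoms: none
Why: Fluoride attacks silicon and the ester fragments to ethene, fluorotrimethylsilane and the carboxylate, whose vinylogous β-keto acid decarboxylates on mild acidification, so no strong acid meets the alkenes or the prenyl group next to the enolised trione.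

Step 21
Reactants: 38 C6–H bicyclic core; 39 (E)-hex-2-enal
Product: 40 enol lactone in which a (4S)-4-propyl-3,4-dihydropyran-2-one is fused to ring A through C6 and the C7 oxygen
Conditions: (5aR,10bS)-2-mesityl-5a,10b-dihydro-4H,6H-indeno[2,1-b][1,2,4]triazolo[4,3-d][1,4]oxazin-2-ium chloride (15 mol%), iPr2NEt, 3,3',5,5'-tetra-tert-butyl-4,4'-diphenoquinone, toluene, 4 Å molecular sieves, rt
Reagents that add atoms: none
Why: Oxidative carbene catalysis, in which carbene and quinone turn the enal into an α,β-unsaturated acyl azolium, C6 of the cyclic 1,3-dicarbonyl adds to its β-carbon (Michael addition) and an enol oxygen is then acylated with release of the catalyst (lactonisation); the chiral triazolylidene should direct C6 to the Si face of the β-carbon and so set the new centre as (S), and which enol oxygen closes the lactone is immaterial because step 22 opens it again.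

Step 22
Reactants: 40 enol lactone
Product: 41 (3S)-3-[(2R,3S,8R)-5-hydroxy-2,3-dimethyl-8-(3-methylbut-2-en-1-yl)-8-[(2R)-5-methyl-2-(prop-1-en-2-yl)hex-5-en-1-yl]-4,7-dioxo-3,4,7,8-tetrahydro-2H-chromen-6-yl]hexanoic acid (target)
Conditions: LiOH, THF/H2O, 0 °C; then cold 1 M HCl to pH 3
Reagents that add atoms: lithium hydroxide, [Li+].[OH-]
Why: Saponification of the enol lactone, an activated ester, is fast at 0 °C, the trione is present as its enolate and thereby shields C3 from epimerisation, and acidification returns the enol and the free acid.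

Compound list
1 | (+)-limonene 1,2-oxide, (4R)-1-methyl-4-(prop-1-en-2-yl)-7-oxabicyclo[4.1.0]heptane, cis/trans mixture at the epoxide | CC12OC1C[C@@H](CC2)C(C)=C | starting material
2 | (4R)-1-methyl-4-(prop-1-en-2-yl)cyclohexane-1,2-diol | CC1(O)C(O)C[C@@H](CC1)C(C)=C | intermediate
3 | (3R)-6-oxo-3-(prop-1-en-2-yl)heptanal | O=CC[C@@H](CCC(C)=O)C(C)=C | intermediate
4 | (3R)-6-oxo-3-(prop-1-en-2-yl)heptanoic acid | OC(=O)C[C@@H](CCC(C)=O)C(C)=C | intermediate
5 | (3R)-6-methyl-3-(prop-1-en-2-yl)hept-6-enoic acid | OC(=O)C[C@@H](CCC(C)=C)C(C)=C | intermediate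
6 | 2-thioxopyridin-1(2H)-yl (3R)-6-methyl-3-(prop-1-en-2-yl)hept-6-enoate (Barton ester) | S=C1C=CC=CN1OC(=O)C[C@@H](CCC(C)=C)C(C)=C | intermediate
7 | (3S)-3-(iodomethyl)-2,6-dimethylhepta-1,6-diene | IC[C@@H](CCC(C)=C)C(C)=C | intermediate
8 | 3-(tert-butoxy)-3-oxopropanoic acid | CC(C)(C)OC(=O)CC(=O)O | starting material
9 | 2,2-diphenylethanol | OCC(c1ccccc1)c1ccccc1 | starting material
10 | tert-butyl 2,2-diphenylethyl propanedioate | CC(C)(C)OC(=O)CC(=O)OCC(c1ccccc1)c1ccccc1 | intermediate
11 | 1-tert-butyl 3-(2,2-diphenylethyl) 2-[(2R)-5-methyl-2-(prop-1-en-2-yl)hex-5-en-1-yl]propanedioate, both epimers at C2 | C=C(C)CC[C@H](CC(C(=O)OC(C)(C)C)C(=O)OCC(c1ccccc1)c1ccccc1)C(=C)C | intermediate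
12 | prenyl bromide, 1-bromo-3-methylbut-2-ene | CC(C)=CCBr | starting material
13 | 1-tert-butyl 3-(2,2-diphenylethyl) (2R)-2-(3-methylbut-2-en-1-yl)-2-[(2R)-5-methyl-2-(prop-1-en-2-yl)hex-5-en-1-yl]propanedioate | C=C(C)CC[C@H](C[C@@](C(=O)OCC(c1ccccc1)c1ccccc1)(CC=C(C)C)C(=O)OC(C)(C)C)C(=C)C | intermediate
14 | tert-butyl (2R)-2-formyl-5-methyl-2-[(2R)-5-methyl-2-(prop-1-en-2-yl)hex-5-en-1-yl]hex-4-enoate | C=C(C)CC[C@H](C[C@@](C=O)(CC=C(C)C)C(=O)OC(C)(C)C)C(=C)C | intermediate
15 | (S)-4-benzyl-3-propionyloxazolidin-2-one | CCC(=O)N1[C@@H](Cc2ccccc2)COC1=O | starting material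
16 | acetaldehyde | CC=O | starting material
17 | (4S)-4-benzyl-3-[(2S,3R)-3-hydroxy-2-methylbutanoyl]oxazolidin-2-one | C[C@@H](O)[C@H](C)C(=O)N1[C@@H](Cc2ccccc2)COC1=O | intermediate
18 | (2S,3R)-3-hydroxy-N-methoxy-N,2-dimethylbutanamide | C[C@@H](O)[C@H](C)C(=O)N(C)OC | intermediate
19 | (2S,3R)-3-[(tert-butyldimethylsilyl)oxy]-N-methoxy-N,2-dimethylbutanamide | C[C@@H](O[Si](C)(C)C(C)(C)C)[C@H](C)C(=O)N(C)OC | intermediate
20 | (3S,4R)-4-[(tert-butyldimethylsilyl)oxy]-3-methylpentan-2-one | C[C@@H](O[Si](C)(C)C(C)(C)C)[C@H](C)C(C)=O | intermediate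
21 | tert-butyl (2R)-2-[(4S,5R)-5-[(tert-butyldimethylsilyl)oxy]-1-hydroxy-4-methyl-3-oxohexyl]-5-methyl-2-[(2R)-5-methyl-2-(prop-1-en-2-yl)hex-5-en-1-yl]hex-4-enoate, both carbinol epimers | C=C(C)CC[C@H](C[C@@](C(O)CC(=O)[C@@H](C)[C@@H](C)O[Si](C)(C)C(C)(C)C)(CC=C(C)C)C(=O)OC(C)(C)C)C(=C)C | intermediate
22 | tert-butyl (2R)-2-[(4S,5R)-5-[(tert-butyldimethylsilyl)oxy]-4-methyl-1,3-dioxohexyl]-5-methyl-2-[(2R)-5-methyl-2-(prop-1-en-2-yl)hex-5-en-1-yl]hex-4-enoate (β-diketone, drawn in the diketo form) | C=C(C)CC[C@H](C[C@@](C(=O)CC(=O)[C@@H](C)[C@@H](C)O[Si](C)(C)C(C)(C)C)(CC=C(C)C)C(=O)OC(C)(C)C)C(=C)C | intermediate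
23 | tert-butyl (2R)-2-[(4S,5R)-5-hydroxy-4-methyl-1,3-dioxohexyl]-5-methyl-2-[(2R)-5-methyl-2-(prop-1-en-2-yl)hex-5-en-1-yl]hex-4-enoate | C=C(C)CC[C@H](C[C@@](C(=O)CC(=O)[C@@H](C)[C@@H](C)O)(CC=C(C)C)C(=O)OC(C)(C)C)C(=C)C | intermediate
24 | tert-butyl (2R)-2-[(5S,6R)-2-hydroxy-5,6-dimethyl-4-oxotetrahydro-2H-pyran-2-yl]-5-methyl-2-[(2R)-5-methyl-2-(prop-1-en-2-yl)hex-5-en-1-yl]hex-4-enoate, both hemiketal epimers | C=C(C)CC[C@H](C[C@@](C1(O)CC(=O)[C@@H](C)[C@@H](C)O1)(CC=C(C)C)C(=O)OC(C)(C)C)C(=C)C | intermediate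
25 | tert-butyl (2R)-2-[(2R,3S)-2,3-dimethyl-4-oxo-3,4-dihydro-2H-pyran-6-yl]-5-methyl-2-[(2R)-5-methyl-2-(prop-1-en-2-yl)hex-5-en-1-yl]hex-4-enoate | C=C(C)CC[C@H](C[C@@](C1=CC(=O)[C@@H](C)[C@@H](C)O1)(CC=C(C)C)C(=O)OC(C)(C)C)C(=C)C | intermediate
26 | tert-butyl (2R)-2-[(2R,3S)-5-iodo-2,3-dimethyl-4-oxo-3,4-dihydro-2H-pyran-6-yl]-5-methyl-2-[(2R)-5-methyl-2-(prop-1-en-2-yl)hex-5-en-1-yl]hex-4-enoate | C=C(C)CC[C@H](C[C@@](C1=C(I)C(=O)[C@@H](C)[C@@H](C)O1)(CC=C(C)C)C(=O)OC(C)(C)C)C(=C)C | intermediate
27 | trimethylsilyl (2R)-2-[(2R,3S)-5-iodo-2,3-dimethyl-4-oxo-3,4-dihydro-2H-pyran-6-yl]-5-methyl-2-[(2R)-5-methyl-2-(prop-1-en-2-yl)hex-5-en-1-yl]hex-4-enoate | C=C(C)CC[C@H](C[C@@](C1=C(I)C(=O)[C@@H](C)[C@@H](C)O1)(CC=C(C)C)C(=O)O[Si](C)(C)C)C(=C)C | intermediate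
28 | (2R)-2-[(2R,3S)-5-iodo-2,3-dimethyl-4-oxo-3,4-dihydro-2H-pyran-6-yl]-5-methyl-2-[(2R)-5-methyl-2-(prop-1-en-2-yl)hex-5-en-1-yl]hex-4-enoic acid | C=C(C)CC[C@H](C[C@@](C1=C(I)C(=O)[C@@H](C)[C@@H](C)O1)(CC=C(C)C)C(=O)O)C(=C)C | intermediate
29 | Meldrum's acid, 2,2-dimethyl-1,3-dioxane-4,6-dione | CC1(C)OC(=O)CC(=O)O1 | starting material
30 | 2-(trimethylsilyl)ethanol | C[Si](C)(C)CCO | starting material
31 | (2R)-2-[(2R,3S)-5-iodo-2,3-dimethyl-4-oxo-3,4-dihydro-2H-pyran-6-yl]-5-methyl-2-[(2R)-5-methyl-2-(prop-1-en-2-yl)hex-5-en-1-yl]hex-4-enoyl chloride | C=C(C)CC[C@H](C[C@@](C1=C(I)C(=O)[C@@H](C)[C@@H](C)O1)(CC=C(C)C)C(Cl)=O)C(=C)C | intermediate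
32 | 5-acyl-2,2-dimethyl-1,3-dioxane-4,6-dione in which the acyl group is that of acid 28 | C=C(C)CC[C@H](C[C@@](C1=C(I)C(=O)[C@@H](C)[C@@H](C)O1)(CC=C(C)C)C(=O)C1C(=O)OC(C)(C)OC1=O)C(=C)C | intermediate
33 | (4R)-4-[(2R,3S)-5-iodo-2,3-dimethyl-4-oxo-3,4-dihydro-2H-pyran-6-yl]-7-methyl-4-[(2R)-5-methyl-2-(prop-1-en-2-yl)hex-5-en-1-yl]octa-1,6-diene-1,3-dione (acylketene) | C=C(C)CC[C@H](C[C@@](C1=C(I)C(=O)[C@@H](C)[C@@H](C)O1)(CC=C(C)C)C(=O)C=C=O)C(=C)C | intermediate
34 | 2-(trimethylsilyl)ethyl (4R)-4-[(2R,3S)-5-iodo-2,3-dimethyl-4-oxo-3,4-dihydro-2H-pyran-6-yl]-7-methyl-4-[(2R)-5-methyl-2-(prop-1-en-2-yl)hex-5-en-1-yl]-3-oxooct-6-enoate (precursor of the key step) | C=C(C)CC[C@H](C[C@@](C1=C(I)C(=O)[C@@H](C)[C@@H](C)O1)(CC=C(C)C)C(=O)CC(=O)OCC[Si](C)(C)C)C(=C)C | intermediate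
35 | carbon monoxide | [C-]#[O+] | starting material
36 | 2-(trimethylsilyl)ethyl (2R,3S,8R)-5-hydroxy-2,3-dimethyl-8-(3-methylbut-2-en-1-yl)-8-[(2R)-5-methyl-2-(prop-1-en-2-yl)hex-5-en-1-yl]-4,7-dioxo-3,4,7,8-tetrahydro-2H-chromene-6-carboxylate (product of the key step) | C=C(C)CC[C@H](C[C@@]1(CC=C(C)C)C(=O)C(C(=O)OCC[Si](C)(C)C)=C(O)C2=C1O[C@H](C)[C@H](C)C2=O)C(=C)C | intermediate
37 | (2R,3S,8R)-5-hydroxy-2,3-dimethyl-8-(3-methylbut-2-en-1-yl)-8-[(2R)-5-methyl-2-(prop-1-en-2-yl)hex-5-en-1-yl]-4,7-dioxo-3,4,7,8-tetrahydro-2H-chromene-6-carboxylic acid | C=C(C)CC[C@H](C[C@@]1(CC=C(C)C)C(=O)C(C(=O)O)=C(O)C2=C1O[C@H](C)[C@H](C)C2=O)C(=C)C | intermediate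
38 | (2R,3S,8R)-5-hydroxy-2,3-dimethyl-8-(3-methylbut-2-en-1-yl)-8-[(2R)-5-methyl-2-(prop-1-en-2-yl)hex-5-en-1-yl]-2,3-dihydro-4H-chromene-4,7(8H)-dione | C=C(C)CC[C@H](C[C@@]1(CC=C(C)C)C(=O)C=C(O)C2=C1O[C@H](C)[C@H](C)C2=O)C(=C)C | intermediate
39 | (E)-hex-2-enal | CCC/C=C/C=O | starting material
40 | enol lactone of the target acid on the C7 oxygen: (4S)-4-propyl-3,4-dihydropyran-2-one fused at C6–C7 of ring A, other centres as in 38 | C=C(C)CC[C@H](C[C@@]1(CC=C(C)C)C2=C(C(=O)C3=C1O[C@H](C)[C@H](C)C3=O)[C@@H](CCC)CC(=O)O2)C(=C)C | intermediate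
41 | (3S)-3-[(2R,3S,8R)-5-hydroxy-2,3-dimethyl-8-(3-methylbut-2-en-1-yl)-8-[(2R)-5-methyl-2-(prop-1-en-2-yl)hex-5-en-1-yl]-4,7-dioxo-3,4,7,8-tetrahydro-2H-chromen-6-yl]hexanoic acid | C=C(C)CC[C@H](C[C@@]1(CC=C(C)C)C(=O)C([C@@H](CCC)CC(=O)O)=C(O)C2=C1O[C@H](C)[C@H](C)C2=O)C(=C)C | target

Total step count: 22 steps.
Longest linear sequence: 17 steps (steps 1 to 4, 6 to 8 and 13 to 22, from limonene oxide).

Steps most likely to fail

Step 19. The alkenylpalladium iodide formed at C4a may be consumed before CO inserts, by carbopalladation of the prenyl double bond or by direct coupling with the enolate, or the acylpalladium may be captured at oxygen and the enol ester may fail to rearrange. The fallback closes ring A without palladium by making only the C4a–C5 bond, with C5 and C6 both drawn from Meldrum's acid. It sets out from 25. The tert-butyl ester is cleaved as in step 17, through the trimethylsilyl ester F1 to the acid F2. F2 is coupled with 29 (EDC·HCl, 4-(dimethylamino)pyridine, CH2Cl2) to the acyl Meldrum's acid F3. F3 is heated in dilute toluene at 100 °C without alcohol, so that the acylketene F4 acylates the nucleophilic C4a–H of the vinylogous ester in a six-membered Friedel–Crafts-type closure and tautomerises to 38, where the route is rejoined. Steps 16 to 20 and the iodide are then not needed.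

Step 7. The ammonium cation may discriminate the enolate faces poorly, because the α-substituent is far bulkier than in the usual substrates, or the alkylation may be slow at low temperature. The fallback gives up catalyst control and relies on the limonene-derived centre, which makes the two C8 epimers diastereomers. It sets out from 11: prenylation with NaH and 12 in DMF gives 13 together with its C8 epimer, the (2S)-malonate F5. The two are separated by preparative HPLC and 13 re-enters the route at step 8.

Step 21. Facial selection at the β-carbon of the acyl azolium may be poor next to the hindered, strongly hydrogen-bonded trione, or the enol may be acylated at oxygen without C–C bond formation. The fallback replaces acyl azolium catalysis by iminium catalysis. It sets out from 38 and 39: the enantiomer of 2-[diphenyl(trimethylsilyloxy)methyl]pyrrolidine that leaves the Si face of the β-carbon open, with benzoic acid as co-catalyst in CH2Cl2, should give the Michael adduct as its cyclic hemiacetal, the lactol F6. Oxidation of F6 with PhI(OAc)2 and catalytic 2,2,6,6-tetramethylpiperidin-1-oxyl gives lactone 40, where the route is rejoined.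

Further compounds
F1 | step 19 | trimethylsilyl (2R)-2-[(2R,3S)-2,3-dimethyl-4-oxo-3,4-dihydro-2H-pyran-6-yl]-5-methyl-2-[(2R)-5-methyl-2-(prop-1-en-2-yl)hex-5-en-1-yl]hex-4-enoate | C=C(C)CC[C@H](C[C@@](C1=CC(=O)[C@@H](C)[C@@H](C)O1)(CC=C(C)C)C(=O)O[Si](C)(C)C)C(=C)C
F2 | step 19 | (2R)-2-[(2R,3S)-2,3-dimethyl-4-oxo-3,4-dihydro-2H-pyran-6-yl]-5-methyl-2-[(2R)-5-methyl-2-(prop-1-en-2-yl)hex-5-en-1-yl]hex-4-enoic acid | C=C(C)CC[C@H](C[C@@](C1=CC(=O)[C@@H](C)[C@@H](C)O1)(CC=C(C)C)C(=O)O)C(=C)C
F3 | step 19 | 5-acyl-2,2-dimethyl-1,3-dioxane-4,6-dione in which the acyl group is that of acid F2 | C=C(C)CC[C@H](C[C@@](C1=CC(=O)[C@@H](C)[C@@H](C)O1)(CC=C(C)C)C(=O)C1C(=O)OC(C)(C)OC1=O)C(=C)C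
F4 | step 19 | (4R)-4-[(2R,3S)-2,3-dimethyl-4-oxo-3,4-dihydro-2H-pyran-6-yl]-7-methyl-4-[(2R)-5-methyl-2-(prop-1-en-2-yl)hex-5-en-1-yl]octa-1,6-diene-1,3-dione (acylketene) | C=C(C)CC[C@H](C[C@@](C1=CC(=O)[C@@H](C)[C@@H](C)O1)(CC=C(C)C)C(=O)C=C=O)C(=C)C
F5 | step 7 | 1-tert-butyl 3-(2,2-diphenylethyl) (2S)-2-(3-methylbut-2-en-1-yl)-2-[(2R)-5-methyl-2-(prop-1-en-2-yl)hex-5-en-1-yl]propanedioate | C=C(C)CC[C@H](C[C@](C(=O)OCC(c1ccccc1)c1ccccc1)(CC=C(C)C)C(=O)OC(C)(C)C)C(=C)C
F6 | step 21 | lactol corresponding to lactone 40 (2-hydroxy-4-propyl-3,4-dihydro-2H-pyran fused at C6–C7 of ring A, both anomers) | C=C(C)CC[C@H](C[C@@]1(CC=C(C)C)C2=C(C(=O)C3=C1O[C@H](C)[C@H](C)C3=O)[C@@H](CCC)CC(O)O2)C(=C)C
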